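Retrosynthesis: (i) the two ring-B MOM groups come off last. (ii) C4 is re-oxidised to C=O, which makes C3 epimerisable (isoflavanone 12). (iii) O1–C2 and C4–C4a of ring C are cut together, giving aryl ester 10, in which the future C4 sits as acyl carbon on a ring-A oxygen. (iv) The ester C–O bond is cut to acid 9 and diol 5.
Enabling feature: ring A is a 2-substituted resorcinol. O1 and O7 are meta to each other, C8 between them is blocked by the prenyl group, and C4a is ortho to O1 and para to O7. An acyl shift from oxygen to the ortho or to the para carbon therefore gives the same ketone, and its ortho OH lies within reach of the acrylate CH2 (C2).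
Both arenes carry the same 1,3-dioxygen-2-prenyl pattern and come from one building block, 4 (resorcinol, two directed lithiations).
Forward order: 1 → 4; branch A 4 → 5; branch B 4 → 9; ester 10; ring C closes in step 8; C4=O is removed in step 9; deprotection in step 10.
Stereochemistry: C3, the only stereocentre, forms racemic in step 8 and is set as R in step 9 by catalyst-controlled transfer hydrogenation with dynamic kinetic resolution.

Key step: step 8

Remarks: prenyl = 3-methylbut-2-en-1-yl; MOM = methoxymethyl; isoflavonoid numbering is used (O1, C2, C3, C4, C4a–C8a; primed numbers for ring B).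
Assumption: the (R,R)-TsDPEN–Ru catalyst follows its usual model for aryl ketones (4R alcohol, cis to the 3-aryl group). If a test run shows the opposite sense, the (S,S) catalyst is used.

Step 1
Reactants: 1 resorcinol
Product: 2 1,3-bis(methoxymethoxy)benzene
Conditions: NaH (2.4 equiv), MOMCl (2.4 equiv), DMF, 0 °C to rt
Reagents that add atoms: chloromethyl methyl ether (MOMCl), COCCl
Why: Williamson-type O-alkylation of the bis-phenoxide, with MOM chosen because it directs both later lithiations and leaves under mild acid.

Step 2
Reactants: 2 1,3-bis(methoxymethoxy)benzene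
Product: 4 1,3-bis(methoxymethoxy)-2-prenylbenzene, via aryllithium 3 (not isolated)
Conditions: n-BuLi (1.1 equiv), THF, 0 °C to rt; prenyl bromide, −78 °C to rt
Reagents that add atoms: prenyl bromide (1-bromo-3-methylbut-2-ene), CC(C)=CCBr
Why: Directed ortho-metalation goes to C2, the position flanked by both OMOM groups, and the aryllithium displaces bromide at the primary end of prenyl bromide (SN2), so the linear prenyl group results.

Step 3
Reactants: 4 1,3-bis(methoxymethoxy)-2-prenylbenzene
Product: 5 2-prenylbenzene-1,3-diol (2-prenylresorcinol)
Conditions: HCl (cat.), MeOH, 40 °C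
Reagents that add atoms: none
Why: Acid-catalysed transacetalisation of aryl MOM ethers to methanol is faster than protonation of the trisubstituted alkene, a selectivity with broad precedent for ortho-prenylphenols.

Step 4
Reactants: 4 1,3-bis(methoxymethoxy)-2-prenylbenzene
Product: 7 ethyl 2-[2,4-bis(methoxymethoxy)-3-prenylphenyl]-2-oxoacetate, via aryllithium 6 (not isolated)
Conditions: n-BuLi, TMEDA (1.2 equiv each), Et2O, 0 °C; cannulated into diethyl oxalate (3 equiv), THF, −78 °C; AcOH, −78 °C
Reagents that add atoms: diethyl oxalate, CCOC(=O)C(=O)OCC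
Why: A second directed ortho-metalation can only go to the equivalent positions C4/C6 next to an OMOM group, and acylation by excess diethyl oxalate under inverse addition stops at the α-keto ester because the tetrahedral adduct survives at −78 °C until the acid quench.

Step 5
Reactants: 7 ethyl 2-[2,4-bis(methoxymethoxy)-3-prenylphenyl]-2-oxoacetate
Product: 8 ethyl 2-[2,4-bis(methoxymethoxy)-3-prenylphenyl]prop-2-enoate
Conditions: MePPh3Br, KOtBu, THF, 0 °C; then 7, 0 °C to rt
Reagents that add atoms: methyltriphenylphosphonium bromide, C[P+](c1ccccc1)(c1ccccc1)c1ccccc1.[Br-]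
Why: Wittig methylenation takes the ketone carbonyl of an aryl glyoxylate in preference to the ester, which is the standard way to 2-arylacrylates.

Step 6
Reactants: 8 ethyl 2-[2,4-bis(methoxymethoxy)-3-prenylphenyl]prop-2-enoate
Product: 9 2-[2,4-bis(methoxymethoxy)-3-prenylphenyl]prop-2-enoic acid
Conditions: LiOH, THF/H2O, rt; cold 0.5 M HCl to pH 4
Reagents that add atoms: lithium hydroxide, [Li+].[OH-]
Why: Ester saponification touches neither the acetals nor the alkenes, and acidification is stopped at pH 4 in the cold to keep the MOM groups.

Step 7
Reactants: 5 2-prenylresorcinol (2.5 equiv); 9 2-[2,4-bis(methoxymethoxy)-3-prenylphenyl]prop-2-enoic acid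
Product: 10 3-hydroxy-2-prenylphenyl 2-[2,4-bis(methoxymethoxy)-3-prenylphenyl]prop-2-enoate
Conditions: DCC, DMAP (10 mol %), CH2Cl2, 0 °C to rt
Reagents that add atoms: none
Why: In this Steglich esterification the two OH groups of 5 are equivalent, so only mono- against di-acylation has to be controlled, which the excess of recoverable 5 does.

Step 8
Reactants: 10 3-hydroxy-2-prenylphenyl 2-[2,4-bis(methoxymethoxy)-3-prenylphenyl]prop-2-enoate
Product: 12 (±)-7-hydroxy-3-[2,4-bis(methoxymethoxy)-3-prenylphenyl]-8-prenylchroman-4-one, via hydroxy enone 11 (not isolated)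
Conditions: hν (254 nm, quartz flow coil), degassed MeCN (5 mM), 20 °C; then Et3N (0.2 equiv), dark, 20 °C
Reagents that add atoms: none
Why: Excitation of the aryl ester cleaves the O–acyl bond homolytically, the caged acyl/aryloxyl radical pair recombines at a ring carbon ortho or para to the oxygen and re-aromatises to ketone 11 (new C4–C4a bond), and after Et3N is added the phenol ortho to the new carbonyl group adds to the CH2 end of the enone (new O1–C2 bond). The closest known reaction type is the one-pot photo-Fries rearrangement/oxa-Michael cyclisation of aryl esters of α,β-unsaturated acids to chroman-4-ones; resorcinol monoesters are known to rearrange this way to 2,4-dihydroxyaryl ketones, and the closure itself is the last event of the classical isoflavanone synthesis from 2-hydroxydeoxybenzoins and formaldehyde. Ring C closes in the 6-endo-trig mode. C3 arises by uncontrolled protonation of the enolate, so 12 is racemic, which is intended because this centre is epimerisable and is set in step 9. The step needs a regioselective acyl shift: C8 is blocked by the prenyl group, and because O1 and O7 are equivalent in the 2-substituted resorcinol, the ortho and the para shift give the same 2,4-dihydroxy-3-prenylphenyl ketone, in which only the chelated ortho OH can reach the CH2. The neutral medium leaves both prenyl groups and the MOM acetals untouched, and MeCN as hydrogen-bond acceptor should suppress excited-state proton transfer from the free OH to the neighbouring double bond.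

Step 9
Reactants: 12 (±)-7-hydroxy-3-[2,4-bis(methoxymethoxy)-3-prenylphenyl]-8-prenylchroman-4-one
Product: 15 (3R)-3-[2,4-bis(methoxymethoxy)-3-prenylphenyl]-8-prenylchroman-7-ol, via cis-isoflavan-4-ol 13 (not isolated), via para-quinone methide 14 (not isolated)
Conditions: RuCl[(R,R)-TsDPEN](mesitylene) (3 mol %), HCO2H/Et3N (5:2), EtOAc, 45 °C
Reagents that add atoms: none
Why: Noyori-type asymmetric transfer hydrogenation with dynamic kinetic resolution and in-flask deoxygenation is known for isoflavanones: C3 epimerises through the enol under Et3N, the (R,R) catalyst reduces only the (3R) ketone to the cis (3R,4R) alcohol 13 and so sets C3, 13 ionises in the formic acid medium (helped by O1 and the para 7-OH) to 14, which takes a second hydride at C4, and this catalyst does not reduce isolated alkenes.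

Step 10
Reactants: 15 (3R)-3-[2,4-bis(methoxymethoxy)-3-prenylphenyl]-8-prenylchroman-7-ol
Product: 16 Kanzonol X
Conditions: HCl (cat.), MeOH, 40 °C, stopped at full conversion
Reagents that add atoms: none
Why: This is the same acid-catalysed transacetalisation as in step 3; C3 is not epimerisable in the isoflavan, and short contact at mild temperature keeps the ortho-prenylphenol units from closing to dimethylchromans.

Compound list
1 | resorcinol | Oc1cccc(O)c1 | starting material
2 | 1,3-bis(methoxymethoxy)benzene | COCOc1cccc(OCOC)c1 | intermediate
3 | 2,6-bis(methoxymethoxy)phenyllithium | [Li]c1c(OCOC)cccc1OCOC | intermediate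
4 | 1,3-bis(methoxymethoxy)-2-prenylbenzene | CC(C)=CCc1c(OCOC)cccc1OCOC | intermediate
5 | 2-prenylbenzene-1,3-diol | CC(C)=CCc1c(O)cccc1O | intermediate
6 | [2,4-bis(methoxymethoxy)-3-prenylphenyl]lithium | [Li]c1ccc(OCOC)c(CC=C(C)C)c1OCOC | intermediate
7 | ethyl 2-[2,4-bis(methoxymethoxy)-3-prenylphenyl]-2-oxoacetate | CCOC(=O)C(=O)c1ccc(OCOC)c(CC=C(C)C)c1OCOC | intermediate
8 | ethyl 2-[2,4-bis(methoxymethoxy)-3-prenylphenyl]prop-2-enoate | C=C(C(=O)OCC)c1ccc(OCOC)c(CC=C(C)C)c1OCOC | intermediate
9 | 2-[2,4-bis(methoxymethoxy)-3-prenylphenyl]prop-2-enoic acid | C=C(C(=O)O)c1ccc(OCOC)c(CC=C(C)C)c1OCOC | intermediate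
10 | 3-hydroxy-2-prenylphenyl 2-[2,4-bis(methoxymethoxy)-3-prenylphenyl]prop-2-enoate | C=C(C(=O)Oc1cccc(O)c1CC=C(C)C)c1ccc(OCOC)c(CC=C(C)C)c1OCOC | intermediate
11 | 1-(2,4-dihydroxy-3-prenylphenyl)-2-[2,4-bis(methoxymethoxy)-3-prenylphenyl]prop-2-en-1-one | C=C(C(=O)c1ccc(O)c(CC=C(C)C)c1O)c1ccc(OCOC)c(CC=C(C)C)c1OCOC | intermediate
12 | (±)-7-hydroxy-3-[2,4-bis(methoxymethoxy)-3-prenylphenyl]-8-prenylchroman-4-one (racemic) | CC(C)=CCc1c(OCOC)ccc(C2COc3c(ccc(O)c3CC=C(C)C)C2=O)c1OCOC | intermediate
13 | (3R,4R)-3-[2,4-bis(methoxymethoxy)-3-prenylphenyl]-8-prenylchroman-4,7-diol (cis) | CC(C)=CCc1c(OCOC)ccc([C@@H]2COc3c(ccc(O)c3CC=C(C)C)[C@@H]2O)c1OCOC | intermediate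
14 | (3R)-3-[2,4-bis(methoxymethoxy)-3-prenylphenyl]-8-prenyl-2,3-dihydro-7H-chromen-7-one (para-quinone methide) | CC(C)=CCC1=C2OC[C@@H](c3ccc(OCOC)c(CC=C(C)C)c3OCOC)C=C2C=CC1=O | intermediate
15 | (3R)-3-[2,4-bis(methoxymethoxy)-3-prenylphenyl]-8-prenylchroman-7-ol | CC(C)=CCc1c(OCOC)ccc([C@@H]2COc3c(ccc(O)c3CC=C(C)C)C2)c1OCOC | intermediate
16 | Kanzonol X, 4-[(3R)-7-hydroxy-8-prenylchroman-3-yl]-2-prenylbenzene-1,3-diol | CC(C)=CCc1c(O)ccc([C@@H]2COc3c(ccc(O)c3CC=C(C)C)C2)c1O | target

Total step count: 10. Longest linear sequence: 9 steps (1, 2, 4, 5, 6, 7, 8, 9, 10).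

Steps most likely to fail

1. Step 8.
- What may go wrong: the radical pair may escape from the solvent cage, which loses the acyl group. The aryl acrylate chromophore and the strongly absorbing product may screen the light. The acrylate may polymerise by a radical path. Light may induce proton transfer from the free OH to the prenyl double bond.
- Fallback, from 9 and 5 back to 12: the light-driven shift is replaced by a metal-templated acylation. Acid 9 is treated with 1-chloro-N,N,2-trimethylprop-1-en-1-amine in CH2Cl2 at 0 °C to give the 2-arylacryloyl chloride F1 under neutral conditions.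
- Diol 5 is deprotonated with EtMgBr (2 equiv) in Et2O, and the solvent is changed to toluene to give the bis(bromomagnesium) resorcinolate F2.
- The two are combined in toluene at rt. Ortho-specific C-acylation in the coordination sphere of magnesium is known for aryloxymagnesium bromides and α,β-unsaturated acyl chlorides. It should give 11, which closes to 12 after aqueous NH4Cl work-up and brief contact with Et3N.

2. Step 9.
- What may go wrong: hydride transfer to the electron-rich ketone with its free para OH may be slow. The alcohol may ionise incompletely in the buffered medium. Configuration may be lost if the quinone methide gives up the C3 proton before it takes the hydride.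
- Fallback, from 13 back to 15: reduction and deoxygenation are separated. The transfer hydrogenation is run at 20 °C with HCO2Na in EtOAc/H2O, so that it stops at 13, which is isolated.
- Ac2O/pyridine gives the 4,7-diacetate F3.
- NaBH4 with aqueous NaOH (1 equiv) in THF/EtOH at 0 °C cleaves the aryl acetate. The phenoxide expels the 4-acetate (1,6-elimination), and the quinone methide is trapped at once by borohydride. This is the known base-triggered deoxygenation of para-hydroxybenzyl esters, and it should give 15 without any acid.

3. Step 4.
- What may go wrong: deprotonation at the benzylic, allylic CH2 of the prenyl group may compete with ring lithiation. The aryllithium may add twice to the oxalate.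
- Fallback, from 5 back to 6: deprotonation is replaced by halogen–metal exchange. The free resorcinol ring of 5 is brominated with NBS (1.0 equiv) in CH2Cl2 at −78 °C, where the activated ring should take up Br+ faster than the alkene, to give 4-bromo-2-prenylresorcinol F4.
- NaH/MOMCl in DMF gives the bis-MOM aryl bromide F5.
- n-BuLi in THF at −78 °C exchanges bromine for lithium faster than any C–H is removed and gives 6, which is carried into the oxalate quench of step 4.

Further compounds
F1 | step 8 | 2-[2,4-bis(methoxymethoxy)-3-prenylphenyl]prop-2-enoyl chloride | C=C(C(=O)Cl)c1ccc(OCOC)c(CC=C(C)C)c1OCOC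
F2 | step 8 | bis(bromomagnesium) 2-prenylbenzene-1,3-diolate | CC(C)=CCc1c(O[Mg]Br)cccc1O[Mg]Br
F3 | step 9 | (3R,4R)-3-[2,4-bis(methoxymethoxy)-3-prenylphenyl]-8-prenylchroman-4,7-diyl diacetate | CC(C)=CCc1c(OCOC)ccc([C@@H]2COc3c(ccc(OC(C)=O)c3CC=C(C)C)[C@@H]2OC(C)=O)c1OCOC
F4 | step 4 | 4-bromo-2-prenylbenzene-1,3-diol | CC(C)=CCc1c(O)ccc(Br)c1O
F5 | step 4 | 1-bromo-2,4-bis(methoxymethoxy)-3-prenylbenzene | CC(C)=CCc1c(OCOC)ccc(Br)c1OCOC
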